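**Retrosynthetic overview**

1. The target is the all-(2R,3S) tetraflavanoid fisetinidol-(4α→6)-fisetinidol-(4α→6)-catechin-(8←4α)-fisetinidol; the last disconnection removes 13 benzyl and 3 triethylsilyl (TES) ethers.
2. Enabling feature: C4 of unit 2 is a methine held between two electron-rich aryl carbons, C4a of its own resorcinol-type ring A (para to O7, ortho to O1) and C6 of the phloroglucinol-type ring A of catechin unit 3 (between O5 and O7); it is therefore an aldehyde carbon that has been arylated twice.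
3. Key disconnection: C4–C4a (closure of ring C of unit 2) together with C4–C6 (interflavan bond) leads to the acyclic α-silyloxy-β-aryloxy aldehyde 19 and biflavanoid 13, united in one acid-catalysed tandem Friedel–Crafts operation.
4. Ring C of units 4 and 1 comes from one flavan-4-ol 12, made by cyclising aldehyde 9 through the same kind of C4–C4a bond; 12 alkylates tetra-O-benzylcatechin (→ 13) and resorcinol (→ 15). Every C2/C3 pair comes from one Sharpless epoxide 5, opened at its benzylic carbon by a phenoxide with inversion.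
5. Ring order: catechin rings (chiral pool) → ring C of units 4 and 1 (one flavan-4-ol) → ring C of unit 2 (key step) → deprotection.

Key step: step 15

Remark: fisetinidol = (2R,3S)-flavan-3,7,3',4'-tetraol and catechin = (2R,3S)-flavan-3,5,7,3',4'-pentaol; 4α means the C4 substituent is trans to the 3-oxygen (2,3-trans-3,4-trans). Unit 1 is the terminal fisetinidol, unit 2 the middle fisetinidol, unit 3 the catechin and unit 4 the fisetinidol on C8 of unit 3; rings A (benzo), B (catechol) and C (pyran) have their usual meaning in each unit. It is assumed that the secondary TES ethers survive the cold Lewis-acid steps 8, 9, 10 and 15; a TES group lost from unit 1 before step 13 would be restored there, and any lost in step 15 converge at step 16.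

**Route**

Step 1
Reactants: 1 3,4-bis(benzyloxy)benzaldehyde; 2 triethyl phosphonoacetate
Product: 3 ethyl (E)-3-[3,4-bis(benzyloxy)phenyl]prop-2-enoate
Conditions: NaH, THF, 0 °C to rt
Reagents that add atoms: none
Why: Horner–Wadsworth–Emmons olefination of an aromatic aldehyde with a stabilised phosphonate should give the (E)-cinnamate.

Step 2
Reactants: 3 ethyl (E)-3-[3,4-bis(benzyloxy)phenyl]prop-2-enoate
Product: 4 (E)-3-[3,4-bis(benzyloxy)phenyl]prop-2-en-1-ol
Conditions: i-Bu2AlH (2.2 equiv), CH2Cl2, −78 °C; aq. potassium sodium tartrate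
Reagents that add atoms: none
Why: 1,2-Reduction of an enoate by a dialkylaluminium hydride gives the allylic alcohol without touching the alkene or the benzyl ethers.

Step 3
Reactants: 4 (E)-3-[3,4-bis(benzyloxy)phenyl]prop-2-en-1-ol
Product: 5 [(2S,3S)-3-[3,4-bis(benzyloxy)phenyl]oxiran-2-yl]methanol
Conditions: Ti(OiPr)4 (10 mol%), L-(+)-diethyl tartrate (12 mol%), t-BuOOH (2 equiv, decane), 4 Å MS, CH2Cl2, −20 °C; NaOH/brine work-up, used promptly
Reagents that add atoms: tert-butyl hydroperoxide CC(C)(C)OO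
Why: Sharpless asymmetric epoxidation, in which the L-(+)-tartrate ligand delivers oxygen to the face of the (E)-allylic alcohol that sets both epoxide carbons as S; the non-acidic work-up protects the electron-rich aryl epoxide.

Step 4
Reactants: 5 [(2S,3S)-3-[3,4-bis(benzyloxy)phenyl]oxiran-2-yl]methanol; 6 3-(benzyloxy)phenol
Product: 7 (2S,3R)-3-[3,4-bis(benzyloxy)phenyl]-3-[3-(benzyloxy)phenoxy]propane-1,2-diol
Conditions: 6 (1.5 equiv), Cs2CO3 (0.2 equiv), DMF, 70 °C
Reagents that add atoms: none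
Why: SN2 opening of a 3-aryl-2,3-epoxy alcohol by a phenoxide at the benzylic carbon (known for 3-arylglycidols) proceeds with inversion, setting the benzylic centre as R and the anti O,O relationship that becomes 2,3-trans in the flavan.

Step 5
Reactants: 7 (2S,3R)-3-[3,4-bis(benzyloxy)phenyl]-3-[3-(benzyloxy)phenoxy]propane-1,2-diol
Product: 8 (2S,3R)-3-[3,4-bis(benzyloxy)phenyl]-3-[3-(benzyloxy)phenoxy]-1,2-bis(triethylsilyloxy)propane
Conditions: Et3SiCl (2.5 equiv), imidazole, DMAP (cat.), DMF, 0 °C to rt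
Reagents that add atoms: chlorotriethylsilane CC[Si](Cl)(CC)CC
Why: Silylation of both hydroxyl groups leaves the stereocentres untouched and prepares the selective oxidation of step 6.

Step 6
Reactants: 8 (2S,3R)-3-[3,4-bis(benzyloxy)phenyl]-3-[3-(benzyloxy)phenoxy]-1,2-bis(triethylsilyloxy)propane
Product: 9 (2R,3R)-3-[3,4-bis(benzyloxy)phenyl]-3-[3-(benzyloxy)phenoxy]-2-(triethylsilyloxy)propanal
Conditions: (COCl)2, DMSO, CH2Cl2, −78 to −40 °C; then Et3N, −78 °C; cold pH 7 work-up, used at once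
Reagents that add atoms: none
Why: Swern conditions are known to cleave and oxidise a primary TES ether selectively beside a secondary one, which should give the α-silyloxy aldehyde in one operation; cold handling guards the α-centre and the β-aryloxy group.

Step 7
Reactants: 10 (+)-catechin
Product: 11 5,7,3',4'-tetra-O-benzyl-(+)-catechin
Conditions: BnBr (4.4 equiv), K2CO3, DMF, 0 °C to rt
Reagents that add atoms: benzyl bromide BrCc1ccccc1
Why: Williamson etherification under carbonate benzylates the four phenols and leaves the aliphatic 3-hydroxyl free.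

Step 8
Reactants: 9 (2R,3R)-3-[3,4-bis(benzyloxy)phenyl]-3-[3-(benzyloxy)phenoxy]-2-(triethylsilyloxy)propanal
Product: 12 (2R,3S)-7-(benzyloxy)-2-[3,4-bis(benzyloxy)phenyl]-3-(triethylsilyloxy)chroman-4-ol (mixture of C4 epimers)
Conditions: Me2AlCl (1.5 equiv, hexanes), CH2Cl2, −78 °C, 30 min; cold aq. potassium sodium tartrate
Reagents that add atoms: none
Why: Proposed new method: the aluminium-bound aldehyde should be attacked by the ring carbon para to the benzyloxy group and ortho to the ether oxygen of its own aryl ether (6-exo-trig Friedel–Crafts hydroxyalkylation through a chair with the aryl and silyloxy groups equatorial), and the proton of the arenium ion should be taken up by a methyl–aluminium bond as methane, which leaves the dialkoxybenzylic oxygen as a non-acidic aluminium alkoxide that does not ionise at −78 °C, so that the reaction stops at flavan-4-ol 12; C4 forms as a mixture that is erased on later ionisation, and the closest known reaction types are the Me2AlCl-promoted carbonyl-ene and Prins cyclisations arrested at the alcohol in the same way and the Lewis-acid cyclisation of 3-aryloxypropanal acetals to 4-alkoxychromans.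

Step 9
Reactants: 12 (2R,3S)-7-(benzyloxy)-2-[3,4-bis(benzyloxy)phenyl]-3-(triethylsilyloxy)chroman-4-ol; 11 5,7,3',4'-tetra-O-benzyl-(+)-catechin
Product: 13 7,3',4'-tri-O-benzyl-3-O-(triethylsilyl)fisetinidol-(4α→8)-5,7,3',4'-tetra-O-benzylcatechin
Conditions: 11 (3 equiv), Me3SiOTf (0.3 equiv), 4 Å MS, CH2Cl2, −78 to −30 °C; Et3N
Reagents that add atoms: none
Why: Catalytic Me3SiOTf ionises the flavan-4-ol to the flavan-4-yl cation stabilised by the 7-benzyloxy group and O1, and C8 of 11 (the more accessible free position of its phloroglucinol-type ring, used in excess) should capture it on the face anti to the 3-OTES group, setting C4 as 4α; this is the known Lewis-acid Friedel–Crafts coupling of flavan-4-ols and their 4-ethers with benzylated flavan-3-ols.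

Step 10
Reactants: 12 (2R,3S)-7-(benzyloxy)-2-[3,4-bis(benzyloxy)phenyl]-3-(triethylsilyloxy)chroman-4-ol; 14 resorcinol
Product: 15 (2R,3S,4R)-7-(benzyloxy)-2-[3,4-bis(benzyloxy)phenyl]-4-(2,4-dihydroxyphenyl)-3-(triethylsilyloxy)chromane
Conditions: 14 (6 equiv), Me3SiOTf (0.3 equiv), CH2Cl2/Et2O, −78 to −20 °C; Et3N
Reagents that add atoms: none
Why: The same ionisation gives the flavan-4-yl cation, which C4 of resorcinol (ortho and para to its two hydroxyls, used in excess against twofold alkylation) should capture anti to the 3-OTES group to set C4 as 4α (R); this is the classical acid condensation of flavan-3,4-diols with resorcinol.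

Step 11
Reactants: 15 (2R,3S,4R)-7-(benzyloxy)-2-[3,4-bis(benzyloxy)phenyl]-4-(2,4-dihydroxyphenyl)-3-(triethylsilyloxy)chromane; 5 [(2S,3S)-3-[3,4-bis(benzyloxy)phenyl]oxiran-2-yl]methanol
Product: 16 (2R,3S,4R)-7-(benzyloxy)-2-[3,4-bis(benzyloxy)phenyl]-4-[4-[(1R,2S)-1-[3,4-bis(benzyloxy)phenyl]-2,3-dihydroxypropoxy]-2-hydroxyphenyl]-3-(triethylsilyloxy)chromane
Conditions: 5 (1.2 equiv), Cs2CO3 (0.3 equiv), DMF, 60 °C
Reagents that add atoms: none
Why: The same benzylic SN2 epoxide opening with inversion as in step 4 sets the new benzylic centre as R, and it should occur at the phenol para to the flavanyl carbon because the ortho phenol is shielded by the C4 methine and the 3-OTES group against the hindered secondary electrophile.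

Step 12
Reactants: 16 (2R,3S,4R)-7-(benzyloxy)-2-[3,4-bis(benzyloxy)phenyl]-4-[4-[(1R,2S)-1-[3,4-bis(benzyloxy)phenyl]-2,3-dihydroxypropoxy]-2-hydroxyphenyl]-3-(triethylsilyloxy)chromane
Product: 17 (2R,3S,4R)-7-(benzyloxy)-2-[3,4-bis(benzyloxy)phenyl]-4-[2-(benzyloxy)-4-[(1R,2S)-1-[3,4-bis(benzyloxy)phenyl]-2,3-dihydroxypropoxy]phenyl]-3-(triethylsilyloxy)chromane
Conditions: BnBr (1.5 equiv), K2CO3, DMF, 40 °C
Reagents that add atoms: benzyl bromide BrCc1ccccc1
Why: Williamson etherification under carbonate benzylates the remaining phenol (the future 7-oxygen of unit 2) and leaves the aliphatic diol free.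

Step 13
Reactants: 17 (2R,3S,4R)-7-(benzyloxy)-2-[3,4-bis(benzyloxy)phenyl]-4-[2-(benzyloxy)-4-[(1R,2S)-1-[3,4-bis(benzyloxy)phenyl]-2,3-dihydroxypropoxy]phenyl]-3-(triethylsilyloxy)chromane
Product: 18 (2R,3S,4R)-7-(benzyloxy)-2-[3,4-bis(benzyloxy)phenyl]-4-[2-(benzyloxy)-4-[(1R,2S)-1-[3,4-bis(benzyloxy)phenyl]-2,3-bis(triethylsilyloxy)propoxy]phenyl]-3-(triethylsilyloxy)chromane
Conditions: Et3SiCl (2.5 equiv), imidazole, DMAP (cat.), DMF, 0 °C to rt
Reagents that add atoms: chlorotriethylsilane CC[Si](Cl)(CC)CC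
Why: Silylation of the primary and secondary hydroxyl groups as in step 5, with no change at any stereocentre.

Step 14
Reactants: 18 (2R,3S,4R)-7-(benzyloxy)-2-[3,4-bis(benzyloxy)phenyl]-4-[2-(benzyloxy)-4-[(1R,2S)-1-[3,4-bis(benzyloxy)phenyl]-2,3-bis(triethylsilyloxy)propoxy]phenyl]-3-(triethylsilyloxy)chromane
Product: 19 (2R,3S,4R)-7-(benzyloxy)-2-[3,4-bis(benzyloxy)phenyl]-4-[2-(benzyloxy)-4-[(1R,2R)-1-[3,4-bis(benzyloxy)phenyl]-3-oxo-2-(triethylsilyloxy)propoxy]phenyl]-3-(triethylsilyloxy)chromane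
Conditions: (COCl)2, DMSO, CH2Cl2, −78 to −40 °C; then Et3N, −78 °C; cold pH 7 work-up, used at once
Reagents that add atoms: none
Why: Selective Swern cleavage–oxidation of the single primary TES ether, as in step 6, should give the aldehyde while both secondary TES ethers stay in place.

Step 15
Reactants: 19 (2R,3S,4R)-7-(benzyloxy)-2-[3,4-bis(benzyloxy)phenyl]-4-[2-(benzyloxy)-4-[(1R,2R)-1-[3,4-bis(benzyloxy)phenyl]-3-oxo-2-(triethylsilyloxy)propoxy]phenyl]-3-(triethylsilyloxy)chromane; 13 7,3',4'-tri-O-benzyl-3-O-(triethylsilyl)fisetinidol-(4α→8)-5,7,3',4'-tetra-O-benzylcatechin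
Product: 21 [7,3',4'-tri-O-benzyl-3-O-TES-fisetinidol]-(4α→6)-[7,3',4'-tri-O-benzyl-3-O-TES-fisetinidol]-(4α→6)-[5,7,3',4'-tetra-O-benzylcatechin]-(8←4α)-[7,3',4'-tri-O-benzyl-3-O-TES-fisetinidol], via flavan-4-ol 20 (not isolated)
Conditions: 19, Me3SiOTf (0.3 equiv), 4 Å MS, CH2Cl2, −78 °C, 15 min; then 13 (2 equiv), −78 to −30 °C; Et3N
Reagents that add atoms: none
Why: Proposed new method: the acid activates the aldehyde as an oxocarbenium ion that is attacked by C4a of the tethered resorcinol-type ring (para to the 7-benzyloxy group, ortho to the ether oxygen) in a 6-exo-trig Friedel–Crafts hydroxyalkylation, closing ring C of unit 2 through a chair-like transition state with the 2-aryl and 3-silyloxy groups equatorial to give flavan-4-ol 20, which then ionises to the 7-alkoxy-stabilised flavan-4-yl cation and is captured by C6 of the catechin ring of 13. The closest known reaction types are the acid-catalysed twofold arylation of an aldehyde (Baeyer condensation, including its tandem intramolecular/intermolecular variants that give 9-arylxanthenes and 9-arylfluorenes) and the Lewis-acid coupling of flavan-4-ols or their 4-ethers with benzylated flavan-3-ols, here merged in one flask. The only new stereocentre, C4 of unit 2, is controlled by C3 and C2: the arene adds to the half-chair cation on the face anti to the pseudo-equatorial 3-OTES group, giving the all-equatorial 2,3-trans-3,4-trans (4α) arrangement, which is also the thermodynamic one under reversible acid conditions, so the C4 configuration of 20 is of no consequence. The step needs closure at C4a and not at C8 (secured by para-alkoxy activation and the crowding between the two oxygens), six-membered closure and not five-membered closure onto the catechol ring (secured by ring size and the higher nucleophilicity of the resorcinol-type ring), and capture by C6 of the catechin ring and not by a resorcinol-type ring (secured because C6 is the only free position of the sole phloroglucinol-type ring, the most nucleophilic arene present, used in excess). Should 13 add to the aldehyde before ring closure, the resulting trialkoxybenzylic cation closes the same ring by the same C4–C4a bond, so both orders of events converge on 21.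

Step 16
Reactants: 21 the trideca-O-benzyl-tris-O-(triethylsilyl) tetraflavanoid of step 15
Product: 22 trideca-O-benzyl tetraflavanoid with all four 3-hydroxyl groups free
Conditions: HF·pyridine, THF/pyridine, 0 °C to rt
Reagents that add atoms: none
Why: Fluoride-mediated desilylation cleaves the three secondary TES ethers while benzyl ethers, interflavan C–C bonds and all stereocentres are inert.

Step 17
Reactants: 22 the trideca-O-benzyl tetraflavanoid of step 16
Product: 23 fisetinidol-(4α→6)-fisetinidol-(4α→6)-catechin-(8←4α)-fisetinidol (CNP0263622.1)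
Conditions: H2 (1 atm), Pd(OH)2/C, THF/MeOH/H2O, rt
Reagents that add atoms: none
Why: Hydrogenolysis of the thirteen O-benzyl ethers over Pd(OH)2 on carbon is the standard last step for benzylated oligoflavanoids and leaves the ring C–O bonds, the C4–aryl bonds and all eleven stereocentres intact.

**Compound list**

1 | 3,4-bis(benzyloxy)benzaldehyde | O=Cc1ccc(OCc2ccccc2)c(OCc2ccccc2)c1 | starting material
2 | triethyl phosphonoacetate | CCOC(=O)CP(=O)(OCC)OCC | starting material
3 | ethyl (E)-3-[3,4-bis(benzyloxy)phenyl]prop-2-enoate | CCOC(=O)/C=C/c1ccc(OCc2ccccc2)c(OCc2ccccc2)c1 | intermediate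
4 | (E)-3-[3,4-bis(benzyloxy)phenyl]prop-2-en-1-ol | OC/C=C/c1ccc(OCc2ccccc2)c(OCc2ccccc2)c1 | intermediate
5 | [(2S,3S)-3-[3,4-bis(benzyloxy)phenyl]oxiran-2-yl]methanol | O1[C@@H](c2ccc(OCc3ccccc3)c(OCc3ccccc3)c2)[C@@H]1CO | intermediate
6 | 3-(benzyloxy)phenol | Oc1cccc(OCc2ccccc2)c1 | starting material
7 | (2S,3R)-3-[3,4-bis(benzyloxy)phenyl]-3-[3-(benzyloxy)phenoxy]propane-1,2-diol | O(c1cccc(OCc2ccccc2)c1)[C@H](c1ccc(OCc2ccccc2)c(OCc2ccccc2)c1)[C@@H](O)CO | intermediate
8 | (2S,3R)-3-[3,4-bis(benzyloxy)phenyl]-3-[3-(benzyloxy)phenoxy]-1,2-bis(triethylsilyloxy)propane | O(c1cccc(OCc2ccccc2)c1)[C@H](c1ccc(OCc2ccccc2)c(OCc2ccccc2)c1)[C@@H](O[Si](CC)(CC)CC)CO[Si](CC)(CC)CC | intermediate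
9 | (2R,3R)-3-[3,4-bis(benzyloxy)phenyl]-3-[3-(benzyloxy)phenoxy]-2-(triethylsilyloxy)propanal | O(c1cccc(OCc2ccccc2)c1)[C@H](c1ccc(OCc2ccccc2)c(OCc2ccccc2)c1)[C@@H](O[Si](CC)(CC)CC)C=O | intermediate
10 | (+)-catechin, (2R,3S)-flavan-3,5,7,3',4'-pentaol | O[C@H]1Cc2c(O)cc(O)cc2O[C@@H]1c1ccc(O)c(O)c1 | starting material
11 | 5,7,3',4'-tetra-O-benzyl-(+)-catechin | O[C@H]1Cc2c(OCc3ccccc3)cc(OCc3ccccc3)cc2O[C@@H]1c1ccc(OCc2ccccc2)c(OCc2ccccc2)c1 | intermediate
12 | (2R,3S)-7-(benzyloxy)-2-[3,4-bis(benzyloxy)phenyl]-3-(triethylsilyloxy)chroman-4-ol (mixture of C4 epimers) | O(Cc1ccccc1)c1ccc2c(c1)O[C@H](c1ccc(OCc3ccccc3)c(OCc3ccccc3)c1)[C@@H](O[Si](CC)(CC)CC)C2O | intermediate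
13 | 7,3',4'-tri-O-benzyl-3-O-(triethylsilyl)fisetinidol-(4α→8)-5,7,3',4'-tetra-O-benzylcatechin | c1c(OCc9ccccc9)c2c(c([C@@H]3c4ccc(OCc9ccccc9)cc4O[C@H](c4ccc(OCc9ccccc9)c(OCc9ccccc9)c4)[C@H]3O[Si](CC)(CC)CC)c1OCc9ccccc9)O[C@H](c1ccc(OCc9ccccc9)c(OCc9ccccc9)c1)[C@@H](O)C2 | intermediate
14 | resorcinol | Oc1cccc(O)c1 | starting material
15 | (2R,3S,4R)-7-(benzyloxy)-2-[3,4-bis(benzyloxy)phenyl]-4-(2,4-dihydroxyphenyl)-3-(triethylsilyloxy)chromane (2,3-trans-3,4-trans) | O(Cc1ccccc1)c1ccc2c(c1)O[C@H](c1ccc(OCc3ccccc3)c(OCc3ccccc3)c1)[C@@H](O[Si](CC)(CC)CC)[C@@H]2c1ccc(O)cc1O | intermediate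
16 | 15 etherified at the 4-hydroxyl of the dihydroxyphenyl ring (para to the flavanyl carbon) with the (1R,2S)-1-[3,4-bis(benzyloxy)phenyl]-2,3-dihydroxypropyl group; 2-hydroxyl free | O(Cc1ccccc1)c1ccc2c(c1)O[C@H](c1ccc(OCc3ccccc3)c(OCc3ccccc3)c1)[C@@H](O[Si](CC)(CC)CC)[C@@H]2c1ccc(O[C@H](c2ccc(OCc3ccccc3)c(OCc3ccccc3)c2)[C@@H](O)CO)cc1O | intermediate
17 | 2-O-benzyl ether of 16 (free 1,2-diol in the side chain) | O(Cc1ccccc1)c1ccc2c(c1)O[C@H](c1ccc(OCc3ccccc3)c(OCc3ccccc3)c1)[C@@H](O[Si](CC)(CC)CC)[C@@H]2c1ccc(O[C@H](c2ccc(OCc3ccccc3)c(OCc3ccccc3)c2)[C@@H](O)CO)cc1OCc1ccccc1 | intermediate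
18 | bis-O-(triethylsilyl) ether of the side-chain diol of 17 | O(Cc1ccccc1)c1ccc2c(c1)O[C@H](c1ccc(OCc3ccccc3)c(OCc3ccccc3)c1)[C@@H](O[Si](CC)(CC)CC)[C@@H]2c1ccc(O[C@H](c2ccc(OCc3ccccc3)c(OCc3ccccc3)c2)[C@@H](O[Si](CC)(CC)CC)CO[Si](CC)(CC)CC)cc1OCc1ccccc1 | intermediate
19 | aldehyde of 18: side chain (1R,2R)-1-[3,4-bis(benzyloxy)phenyl]-3-oxo-2-(triethylsilyloxy)propoxy | O(Cc1ccccc1)c1ccc2c(c1)O[C@H](c1ccc(OCc3ccccc3)c(OCc3ccccc3)c1)[C@@H](O[Si](CC)(CC)CC)[C@@H]2c1ccc(O[C@H](c2ccc(OCc3ccccc3)c(OCc3ccccc3)c2)[C@@H](O[Si](CC)(CC)CC)C=O)cc1OCc1ccccc1 | intermediate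
20 | [7,3',4'-tri-O-benzyl-3-O-TES-fisetinidol]-(4α→6)-[7,3',4'-tri-O-benzyl-3-O-TES-flavan-3,4-diol] with free 4-hydroxyl on unit 2 (both C4 epimers; not isolated) | O(Cc1ccccc1)c1ccc2c(c1)O[C@H](c1ccc(OCc3ccccc3)c(OCc3ccccc3)c1)[C@@H](O[Si](CC)(CC)CC)[C@@H]2c1cc2c(cc1OCc1ccccc1)O[C@H](c1ccc(OCc3ccccc3)c(OCc3ccccc3)c1)[C@@H](O[Si](CC)(CC)CC)C2O | intermediate
21 | trideca-O-benzyl-tris-O-(triethylsilyl) tetraflavanoid (3-OTES on units 1, 2 and 4; 3-OH of unit 3 free) | O(Cc1ccccc1)c1ccc2c(c1)O[C@H](c1ccc(OCc3ccccc3)c(OCc3ccccc3)c1)[C@@H](O[Si](CC)(CC)CC)[C@@H]2c1cc2c(cc1OCc1ccccc1)O[C@H](c1ccc(OCc3ccccc3)c(OCc3ccccc3)c1)[C@@H](O[Si](CC)(CC)CC)[C@@H]2c1c(OCc9ccccc9)c2c(c([C@@H]3c4ccc(OCc9ccccc9)cc4O[C@H](c4ccc(OCc9ccccc9)c(OCc9ccccc9)c4)[C@H]3O[Si](CC)(CC)CC)c1OCc9ccccc9)O[C@H](c1ccc(OCc9ccccc9)c(OCc9ccccc9)c1)[C@@H](O)C2 | intermediate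
22 | trideca-O-benzyl tetraflavanoid (all 3-OH free) | O(Cc1ccccc1)c1ccc2c(c1)O[C@H](c1ccc(OCc3ccccc3)c(OCc3ccccc3)c1)[C@@H](O)[C@@H]2c1cc2c(cc1OCc1ccccc1)O[C@H](c1ccc(OCc3ccccc3)c(OCc3ccccc3)c1)[C@@H](O)[C@@H]2c1c(OCc9ccccc9)c2c(c([C@@H]3c4ccc(OCc9ccccc9)cc4O[C@H](c4ccc(OCc9ccccc9)c(OCc9ccccc9)c4)[C@H]3O)c1OCc9ccccc9)O[C@H](c1ccc(OCc9ccccc9)c(OCc9ccccc9)c1)[C@@H](O)C2 | intermediate
23 | fisetinidol-(4α→6)-fisetinidol-(4α→6)-catechin-(8←4α)-fisetinidol (CNP0263622.1) | Oc1ccc2c(c1)O[C@H](c1ccc(O)c(O)c1)[C@@H](O)[C@@H]2c1cc2c(cc1O)O[C@H](c1ccc(O)c(O)c1)[C@@H](O)[C@@H]2c1c(O)c2c(c([C@@H]3c4ccc(O)cc4O[C@H](c4ccc(O)c(O)c4)[C@H]3O)c1O)O[C@H](c1ccc(O)c(O)c1)[C@@H](O)C2 | target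

**Step count and risks**

Total step count: 17. Longest linear sequence: 15 steps (steps 1–6, 8, then 10–17).

The three steps most likely to fail are steps 15, 8 and 10; the first two carry proposed methods, and each fallback uses known chemistry.

1. Step 15. What may go wrong: capture of the flavan-4-yl cation by the crowded C6 position of 13 may lose out to capture by resorcinol-type rings of a second molecule of 19 or 20 (self-condensation to oligomers), and heterolysis of the benzylic C2–O1 aryl ether may occur before ring closure. The fallback sets out from 13 and 19 and returns at 21. Bromination of 13 with N-bromosuccinimide (CH2Cl2, −78 °C) at C6 of the catechin ring, its only free and most electron-rich position, should give the 6-bromo derivative of 13 F1. Bromine–lithium exchange (n-BuLi, 2.1 equiv, THF, −78 °C, the first equivalent taking the 3-OH proton) and addition of the aryllithium to aldehyde 19 should give the secondary benzylic alcohol F2 as a mixture of carbinol epimers. Catalytic Me3SiOTf (CH2Cl2, −78 to −40 °C) should then ionise this trialkoxybenzylic alcohol, and the cation is expected to close ring C of unit 2 through the same C4–C4a bond by intramolecular Friedel–Crafts alkylation with all three ring substituents equatorial, giving 21. The interflavan bond is thus made at a site fixed by the bromine, and no free flavan-4-yl cation meets competing arenes.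

2. Step 8. What may go wrong: ionisation of the newly formed dialkoxybenzylic aluminium alkoxide with self-condensation through the free positions of ring A, methyl transfer from aluminium to the aldehyde, and heterolysis of the benzylic aryl ether before ring closure. The fallback sets out from 9 and returns at 12. Pinnick oxidation (NaClO2, NaH2PO4, 2-methyl-2-butene, t-BuOH/H2O, 0 °C) should give (2R,3R)-3-[3,4-bis(benzyloxy)phenyl]-3-[3-(benzyloxy)phenoxy]-2-(triethylsilyloxy)propanoic acid F3. Intramolecular Friedel–Crafts acylation through the mixed anhydride ((CF3CO)2O, CH2Cl2, 0 °C), para to the benzyloxy group as in the standard cyclisation of 3-aryloxypropanoic acids to chroman-4-ones, should give the protected dihydroflavonol (2R,3R)-7-(benzyloxy)-2-[3,4-bis(benzyloxy)phenyl]-3-(triethylsilyloxy)chroman-4-one F4. Reduction with NaBH4 (THF/MeOH, −20 °C), the usual passage from dihydroflavonols to flavan-3,4-diols, should give 12. Ring C is closed through the same C4–C4a bond at the ketone oxidation level, where the product cannot ionise.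

3. Step 10. What may go wrong: twofold alkylation of resorcinol, slow ionisation of 12 in the ether-containing medium and acid-promoted loss of the silyl ether in the presence of free phenols. The fallback sets out from 9 and returns at 15. 1-Bromo-2,4-bis(allyloxy)benzene F5 (from commercial 4-bromoresorcinol, allyl bromide and K2CO3) is lithiated (n-BuLi, THF, −78 °C) and added to 9 to give the benzylic alcohol (2S,3R)-1-[2,4-bis(allyloxy)phenyl]-3-[3,4-bis(benzyloxy)phenyl]-3-[3-(benzyloxy)phenoxy]-2-(triethylsilyloxy)propan-1-ol F6. Catalytic Me3SiOTf (CH2Cl2, −78 °C) should ionise this dialkoxybenzylic alcohol and close ring C of unit 1 by intramolecular Friedel–Crafts alkylation para to the benzyloxy group, with all three ring substituents equatorial, giving the bis-O-allyl ether of 15 F7. Pd(PPh3)4 with morpholine (THF, rt) should remove both allyl groups without touching benzyl or TES ethers, giving 15.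

**Further compounds**

F1 | step 15 | 6-bromo derivative of 13 (bromine on C6 of the catechin ring) | Brc1c(OCc9ccccc9)c2c(c([C@@H]3c4ccc(OCc9ccccc9)cc4O[C@H](c4ccc(OCc9ccccc9)c(OCc9ccccc9)c4)[C@H]3O[Si](CC)(CC)CC)c1OCc9ccccc9)O[C@H](c1ccc(OCc9ccccc9)c(OCc9ccccc9)c1)[C@@H](O)C2
F2 | step 15 | secondary alcohol from addition of 6-lithiated 13 to aldehyde 19 (carbinol epimers) | O(Cc1ccccc1)c1ccc2c(c1)O[C@H](c1ccc(OCc3ccccc3)c(OCc3ccccc3)c1)[C@@H](O[Si](CC)(CC)CC)[C@@H]2c1ccc(O[C@H](c2ccc(OCc3ccccc3)c(OCc3ccccc3)c2)[C@@H](O[Si](CC)(CC)CC)C(O)c2c(OCc9ccccc9)c3c(c([C@@H]4c5ccc(OCc9ccccc9)cc5O[C@H](c5ccc(OCc9ccccc9)c(OCc9ccccc9)c5)[C@H]4O[Si](CC)(CC)CC)c2OCc9ccccc9)O[C@H](c2ccc(OCc9ccccc9)c(OCc9ccccc9)c2)[C@@H](O)C3)cc1OCc1ccccc1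
F3 | step 8 | (2R,3R)-3-[3,4-bis(benzyloxy)phenyl]-3-[3-(benzyloxy)phenoxy]-2-(triethylsilyloxy)propanoic acid | O(c1cccc(OCc2ccccc2)c1)[C@H](c1ccc(OCc2ccccc2)c(OCc2ccccc2)c1)[C@@H](O[Si](CC)(CC)CC)C(=O)O
F4 | step 8 | (2R,3R)-7-(benzyloxy)-2-[3,4-bis(benzyloxy)phenyl]-3-(triethylsilyloxy)chroman-4-one | O(Cc1ccccc1)c1ccc2c(c1)O[C@H](c1ccc(OCc3ccccc3)c(OCc3ccccc3)c1)[C@@H](O[Si](CC)(CC)CC)C2=O
F5 | step 10 | 1-bromo-2,4-bis(allyloxy)benzene | C=CCOc1ccc(Br)c(OCC=C)c1
F6 | step 10 | (2S,3R)-1-[2,4-bis(allyloxy)phenyl]-3-[3,4-bis(benzyloxy)phenyl]-3-[3-(benzyloxy)phenoxy]-2-(triethylsilyloxy)propan-1-ol (carbinol epimers) | O(c1cccc(OCc2ccccc2)c1)[C@H](c1ccc(OCc2ccccc2)c(OCc2ccccc2)c1)[C@@H](O[Si](CC)(CC)CC)C(O)c1ccc(OCC=C)cc1OCC=C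
F7 | step 10 | bis-O-allyl ether of 15 | O(Cc1ccccc1)c1ccc2c(c1)O[C@H](c1ccc(OCc3ccccc3)c(OCc3ccccc3)c1)[C@@H](O[Si](CC)(CC)CC)[C@@H]2c1ccc(OCC=C)cc1OCC=C
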